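**Plan**

Locants: ring B is the quinone ring C1(=O)–C2(side chain)–C3H–C4(=O)–C4a–C8a; ring A is C4a–C8a with OH on C5 and C8; the side chain is C1'–C4'.

1. Retrosynthesis cuts the ester C–O bond at C1' first, then ring B at C4–C4a and C1–C2 in one operation, then C2–C1' (alkynylation), C2'=C3' (cross-metathesis) and C1–C8a (carbamoylation of the arene).
2. Forward: ring A is bought as hydroquinone and given C1 as a diethylamide. C2–C4 are joined to the side chain as a Weinreb ynamide, which is turned into a (Z)-β-stannyl enamide. Ring B closes in step 8, the protecting groups come off, and the ester is made last.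
3. Enabling feature: ring B is an ene-1,4-dione in which each carbonyl carbon sits on an sp2 carbon that can carry lithium. C4a lies between the C5 oxygen and the C8a carboxamide, and C2 is a vinylic carbon cis to C4. The ring is therefore the head-to-tail union of two β-metalated unsaturated amides.
4. Stereochemistry: C1' (R) comes from the catalyst-controlled zinc/ProPhenol alkynylation (step 5) and is carried through unchanged. The E alkene comes from cross-metathesis, and the Z vinylstannane (Sn cis to the amide) from hydroxyl-directed trans-hydrostannation. The acid centre is bought with (R)-2-methylbutanoic acid.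

Key step: step 8

Remark: both stereocentres of the given structure read R (C1' and C2 of the 2-methylbutanoate); (R)-2-methylbutanoic acid and N-methoxy-N-methylprop-2-ynamide are taken as purchasable.

**Route**

Step 1
Reactants: 1 hydroquinone
Product: 2 1,4-bis(methoxymethoxy)benzene
Conditions: NaH, MOMCl, DMF, 0 °C to rt
Reagents that add atoms: chloromethyl methyl ether (MOMCl), COCCl
Why: Williamson etherification of both phenoxides installs acetals that direct ortho-lithiation and survive organolithium reagents.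

Step 2
Reactants: 2 1,4-bis(methoxymethoxy)benzene; 3 N,N-diethylcarbamoyl chloride
Product: 5 N,N-diethyl-2,5-bis(methoxymethoxy)benzamide, via aryllithium 4 (not isolated)
Conditions: n-BuLi, TMEDA, THF, 0 °C; then 3, −78 °C to rt
Reagents that add atoms: none
Why: Directed ortho-metalation next to an OCH2OMe group (all four ring C–H are equivalent), followed by acylation of the aryllithium with the carbamoyl chloride, puts the future C1 on the ring.

Step 3
Reactants: 6 2-methylbut-3-en-2-ol; 7 (E)-but-2-enal (crotonaldehyde)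
Product: 8 (2E)-4-hydroxy-4-methylpent-2-enal
Conditions: second-generation Hoveyda–Grubbs catalyst (cat.), excess 7, CH2Cl2, 40 °C
Reagents that add atoms: none
Why: Olefin cross-metathesis between a hindered tertiary allylic alcohol that homodimerises slowly and an enal used in excess should give the conjugated E alkene with loss of propene.

Step 4
Reactants: 8 (2E)-4-hydroxy-4-methylpent-2-enal
Product: 9 (2E)-4-methyl-4-[(triethylsilyl)oxy]pent-2-enal
Conditions: TESOTf, 2,6-lutidine, CH2Cl2, −78 °C
Reagents that add atoms: triethylsilyl trifluoromethanesulfonate (TESOTf), CC[Si](CC)(CC)OS(=O)(=O)C(F)(F)F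
Why: Silyl triflate silylation caps the tertiary alcohol so that it cannot quench the zinc and lithium reagents used later.

Step 5
Reactants: 9 (2E)-4-methyl-4-[(triethylsilyl)oxy]pent-2-enal; 10 N-methoxy-N-methylprop-2-ynamide
Product: 11 (4R,5E)-4-hydroxy-N-methoxy-N,7-dimethyl-7-[(triethylsilyl)oxy]oct-5-en-2-ynamide
Conditions: Me2Zn, (S,S)-ProPhenol (cat.), Ph3PO (cat.), toluene, 0–4 °C
Reagents that add atoms: none
Why: Dinuclear zinc–ProPhenol alkynylation adds the zinc acetylide 1,2 to the enal under catalyst control; the (S,S)-ligand is expected to give the 4R carbinol (the antipodal ligand gives 4S), to be confirmed on 11 by Mosher ester analysis.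

Step 6
Reactants: 11 (4R,5E)-4-hydroxy-N-methoxy-N,7-dimethyl-7-[(triethylsilyl)oxy]oct-5-en-2-ynamide
Product: 12 (2Z,4R,5E)-4-hydroxy-N-methoxy-N,7-dimethyl-3-(tributylstannyl)-7-[(triethylsilyl)oxy]octa-2,5-dienamide
Conditions: Bu3SnH, [Cp*RuCl]4 (cat.), CH2Cl2, rt
Reagents that add atoms: tributyltin hydride (Bu3SnH), CCCC[SnH](CCCC)CCCC
Why: Hydroxyl-directed ruthenium-catalysed trans-hydrostannation should steer tin to the alkyne carbon next to the free C4–OH and add H and Sn anti, so that Sn lies cis to the amide carbonyl (2Z); C4 is untouched.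

Step 7
Reactants: 12 (2Z,4R,5E)-4-hydroxy-N-methoxy-N,7-dimethyl-3-(tributylstannyl)-7-[(triethylsilyl)oxy]octa-2,5-dienamide
Product: 13 (2Z,4R,5E)-N-methoxy-N,7-dimethyl-3-(tributylstannyl)-4,7-bis[(triethylsilyl)oxy]octa-2,5-dienamide
Conditions: TESCl, imidazole, DMF, 0 °C to rt
Reagents that add atoms: chlorotriethylsilane (TESCl), CC[Si](Cl)(CC)CC
Why: Base-buffered silylation of the secondary alcohol removes the last acidic proton before the organolithium step without protodestannylation.

Step 8
Reactants: 5 N,N-diethyl-2,5-bis(methoxymethoxy)benzamide; 13 (2Z,4R,5E)-N-methoxy-N,7-dimethyl-3-(tributylstannyl)-4,7-bis[(triethylsilyl)oxy]octa-2,5-dienamide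
Product: 18 5,8-bis(methoxymethoxy)-2-[(1R,2E)-4-methyl-1,4-bis[(triethylsilyl)oxy]pent-2-en-1-yl]naphthalene-1,4-dione, via aryllithium 14 (not isolated), via lithium hemiaminal 15 (not isolated), via vinyllithium 16 (not isolated), via dilithium bis-hemiaminal 17 (not isolated)
Conditions: 5, s-BuLi, TMEDA, THF, −78 °C; then 13, −78 °C; then MeLi, −78 to −20 °C; then H2O
Reagents that add atoms: none
Why: s-BuLi/TMEDA should remove the one ring proton of 5 that lies between the amide and an OCH2OMe group to give 14, which adds to the Weinreb carbonyl of 13 (C4–C4a bond) to give the chelated hemiaminal 15; MeLi then exchanges tin for lithium, and the vinyllithium 16, held cis to the aryl group by the Z double bond, attacks the neighbouring diethylamide (C1–C2 bond) to give 17, which water opens to the ene-dione with loss of HNEt2 and HN(OMe)Me, so no oxidant is needed. The closest known reaction types are the one-flask directed ortho-metalation/carbanionic ring closure of N,N-diethylbenzamides to anthraquinones and the Parham-type cyclisation of vinyllithiums made from vinylstannanes. Ring B closes by a 6-exo-trig acyl substitution of the C2 carbanion on the C1 amide carbonyl. No stereocentre is formed, and C1' keeps its configuration because its oxygen is silylated and no step makes that carbon a carbanion or a cation. The step needs site-selective lithiation (secured by the two flanking directing groups), addition of 14 to the Weinreb carbonyl instead of tin–lithium exchange or conjugate addition (aryllithiums do not exchange with vinylstannanes at −78 °C and the β-carbon is fully substituted), and a single addition at each carbonyl (secured by the two stable tetrahedral intermediates).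

Step 9
Reactants: 18 5,8-bis(methoxymethoxy)-2-[(1R,2E)-4-methyl-1,4-bis[(triethylsilyl)oxy]pent-2-en-1-yl]naphthalene-1,4-dione
Product: 19 5,8-dihydroxy-2-[(1R,2E)-4-methyl-1,4-bis[(triethylsilyl)oxy]pent-2-en-1-yl]naphthalene-1,4-dione
Conditions: MgBr2·OEt2, Et2O/CH2Cl2, 0 °C to rt; aqueous work-up
Reagents that add atoms: none
Why: Chelation-assisted Lewis-acid cleavage of the two aryl methoxymethyl acetals, each held next to a peri quinone carbonyl, should free the naphthazarin hydroxyls while the silyl ethers and C1' are left alone.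

Step 10
Reactants: 19 5,8-dihydroxy-2-[(1R,2E)-4-methyl-1,4-bis[(triethylsilyl)oxy]pent-2-en-1-yl]naphthalene-1,4-dione
Product: 20 2-[(1R,2E)-1,4-dihydroxy-4-methylpent-2-en-1-yl]-5,8-dihydroxynaphthalene-1,4-dione
Conditions: HF·pyridine, pyridine, THF, 0 °C to rt
Reagents that add atoms: none
Why: Buffered fluoride desilylation frees both side-chain hydroxyls without acid strong enough to ionise the allylic C–O bonds, so C1' is kept.

Step 11
Reactants: 20 2-[(1R,2E)-1,4-dihydroxy-4-methylpent-2-en-1-yl]-5,8-dihydroxynaphthalene-1,4-dione; 21 (2R)-2-methylbutanoic acid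
Product: 22 (1R,2E)-1-(5,8-dihydroxy-1,4-dioxo-1,4-dihydronaphthalen-2-yl)-4-hydroxy-4-methylpent-2-en-1-yl (2R)-2-methylbutanoate
Conditions: DCC, DMAP (cat.), CH2Cl2, 0 °C
Reagents that add atoms: none
Why: Steglich esterification should acylate only the secondary allylic hydroxyl, because the tertiary hydroxyl is too hindered and the two phenols are tied up in hydrogen bonds to the quinone carbonyls; low temperature and catalytic DMAP keep the α-centre of the acid from epimerising.

**Compound list**

1 | hydroquinone | Oc1ccc(O)cc1 | starting material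
2 | 1,4-bis(methoxymethoxy)benzene | COCOc1ccc(OCOC)cc1 | intermediate
3 | N,N-diethylcarbamoyl chloride | CCN(CC)C(Cl)=O | starting material
4 | [2,5-bis(methoxymethoxy)phenyl]lithium | COCOc1ccc(OCOC)c([Li])c1 | intermediate (not isolated)
5 | N,N-diethyl-2,5-bis(methoxymethoxy)benzamide | CCN(CC)C(=O)c1cc(OCOC)ccc1OCOC | intermediate
6 | 2-methylbut-3-en-2-ol | C=CC(C)(C)O | starting material
7 | (E)-but-2-enal | C/C=C/C=O | starting material
8 | (2E)-4-hydroxy-4-methylpent-2-enal | O=C/C=C/C(C)(C)O | intermediate
9 | (2E)-4-methyl-4-[(triethylsilyl)oxy]pent-2-enal | O=C/C=C/C(C)(C)O[Si](CC)(CC)CC | intermediate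
10 | N-methoxy-N-methylprop-2-ynamide | C#CC(=O)N(C)OC | starting material
11 | (4R,5E)-4-hydroxy-N-methoxy-N,7-dimethyl-7-[(triethylsilyl)oxy]oct-5-en-2-ynamide | O[C@H](/C=C/C(C)(C)O[Si](CC)(CC)CC)C#CC(=O)N(C)OC | intermediate
12 | (2Z,4R,5E)-4-hydroxy-N-methoxy-N,7-dimethyl-3-(tributylstannyl)-7-[(triethylsilyl)oxy]octa-2,5-dienamide | O[C@H](/C=C/C(C)(C)O[Si](CC)(CC)CC)/C(=C/C(=O)N(C)OC)[Sn](CCCC)(CCCC)CCCC | intermediate
13 | (2Z,4R,5E)-N-methoxy-N,7-dimethyl-3-(tributylstannyl)-4,7-bis[(triethylsilyl)oxy]octa-2,5-dienamide | CC[Si](CC)(CC)O[C@H](/C=C/C(C)(C)O[Si](CC)(CC)CC)/C(=C/C(=O)N(C)OC)[Sn](CCCC)(CCCC)CCCC | intermediate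
14 | [2-(diethylcarbamoyl)-3,6-bis(methoxymethoxy)phenyl]lithium | CCN(CC)C(=O)c1c([Li])c(OCOC)ccc1OCOC | intermediate (not isolated)
15 | lithium hemiaminal from addition of 14 to the Weinreb carbonyl of 13 (tin retained) | CC[Si](CC)(CC)O[C@H](/C=C/C(C)(C)O[Si](CC)(CC)CC)/C(=C/C(O[Li])(N(C)OC)c1c(OCOC)ccc(OCOC)c1C(=O)N(CC)CC)[Sn](CCCC)(CCCC)CCCC | intermediate (not isolated)
16 | vinyllithium from tin–lithium exchange of 15 | CC[Si](CC)(CC)O[C@H](/C=C/C(C)(C)O[Si](CC)(CC)CC)/C(=C/C(O[Li])(N(C)OC)c1c(OCOC)ccc(OCOC)c1C(=O)N(CC)CC)[Li] | intermediate (not isolated)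
17 | ring-closed dilithium bis-hemiaminal (1-diethylamino-4-[methoxy(methyl)amino]-1,4-dihydronaphthalene-1,4-diolate) | CC[Si](CC)(CC)O[C@H](/C=C/C(C)(C)O[Si](CC)(CC)CC)C1=CC(O[Li])(N(C)OC)c2c(OCOC)ccc(OCOC)c2C1(O[Li])N(CC)CC | intermediate (not isolated)
18 | 5,8-bis(methoxymethoxy)-2-[(1R,2E)-4-methyl-1,4-bis[(triethylsilyl)oxy]pent-2-en-1-yl]naphthalene-1,4-dione | CC[Si](CC)(CC)O[C@H](/C=C/C(C)(C)O[Si](CC)(CC)CC)C1=CC(=O)c2c(OCOC)ccc(OCOC)c2C1=O | intermediate
19 | 5,8-dihydroxy-2-[(1R,2E)-4-methyl-1,4-bis[(triethylsilyl)oxy]pent-2-en-1-yl]naphthalene-1,4-dione | CC[Si](CC)(CC)O[C@H](/C=C/C(C)(C)O[Si](CC)(CC)CC)C1=CC(=O)c2c(O)ccc(O)c2C1=O | intermediate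
20 | 2-[(1R,2E)-1,4-dihydroxy-4-methylpent-2-en-1-yl]-5,8-dihydroxynaphthalene-1,4-dione | O[C@H](/C=C/C(C)(C)O)C1=CC(=O)c2c(O)ccc(O)c2C1=O | intermediate
21 | (2R)-2-methylbutanoic acid | CC[C@@H](C)C(=O)O | starting material
22 | (1R,2E)-1-(5,8-dihydroxy-1,4-dioxo-1,4-dihydronaphthalen-2-yl)-4-hydroxy-4-methylpent-2-en-1-yl (2R)-2-methylbutanoate | CC[C@@H](C)C(=O)O[C@H](/C=C/C(C)(C)O)C1=CC(=O)c2c(O)ccc(O)c2C1=O | target

**Step count and risks**

Total step count: 11. Longest linear sequence: 9 steps (steps 3 to 11, from 6 and 7 to 22).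

Step 8 is the most likely to fail. MeLi may attack the diethylamide or the hemiaminal may collapse before tin–lithium exchange is complete. The alkoxide of 15 may also close onto the amide to a lactone, or the vinyllithium may be protonated before it closes the ring. The fallback closes ring B in two stages by aldehyde chemistry and sets out from 2 and 13. Aryllithium 4 is quenched with DMF to give 2,5-bis(methoxymethoxy)benzaldehyde F1. F1 is converted in the flask with LiN(Me)CH2CH2NMe2 and then n-BuLi into the C6-lithiated lithium α-amino alkoxide F2, which is added to 13 at −78 °C and worked up with water to give the stannyl keto aldehyde F3. Iododestannylation (I2, CH2Cl2, 0 °C) gives the (Z)-vinyl iodide F4 with retention. An intramolecular Nozaki–Hiyama–Kishi reaction (CrCl2, NiCl2 cat., DMF) then forms the C1–C2 bond to give the hydroxy enone F5. Oxidation with Dess–Martin periodinane comes back to the route at 18.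

Step 6 is the second risk. The conjugated amide may compete with the hydroxyl as the directing group, so tin is delivered to C2 instead of C3, or the anti sense of addition is lost. The fallback replaces the catalytic hydrostannation by a stoichiometric stannylcupration and sets out from 11. Compound 11 is silylated first (TESCl, imidazole, DMF) to the bis-silyl ynamide F6. Conjugate addition of Bu3SnCu(SPh)Li in THF puts tin on C3 by the polarity of the ynamide. The adduct is left to equilibrate at −48 °C before the methanol quench, so that tin ends cis to the carbonyl. This comes back to the route at 13.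

Step 9 is the third risk. The Lewis acid may strip the silyl ethers or ionise the allylic C–O bonds, after which the freed 1,4-diol can close to a dihydrofuran or C1' can scramble. The fallback changes the order of unmasking so that C1' is acylated before the acetals are opened; it sets out from 18. HF·pyridine first gives the diol 2-[(1R,2E)-1,4-dihydroxy-4-methylpent-2-en-1-yl]-5,8-bis(methoxymethoxy)naphthalene-1,4-dione F7. Steglich esterification with 21 (DCC, DMAP cat.) gives the bis-acetal ester F8. The acetals are then cleaved last with MgBr2·OEt2, when no free carbinol is left to cyclise and the C1'–O bond is deactivated by the acyl group and the quinone. This comes back to the route at 22.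

Further compounds
F1 | step 8 | 2,5-bis(methoxymethoxy)benzaldehyde | COCOc1ccc(OCOC)c(C=O)c1
F2 | step 8 | lithium [2-lithio-3,6-bis(methoxymethoxy)phenyl]{[2-(dimethylamino)ethyl](methyl)amino}methanolate (not isolated) | CN(C)CCN(C)C(O[Li])c1c([Li])c(OCOC)ccc1OCOC
F3 | step 8 | 3,6-bis(methoxymethoxy)-2-[(2Z,4R,5E)-7-methyl-3-(tributylstannyl)-4,7-bis[(triethylsilyl)oxy]octa-2,5-dienoyl]benzaldehyde | CC[Si](CC)(CC)O[C@H](/C=C/C(C)(C)O[Si](CC)(CC)CC)/C(=C/C(=O)c1c(OCOC)ccc(OCOC)c1C=O)[Sn](CCCC)(CCCC)CCCC
F4 | step 8 | 2-[(2Z,4R,5E)-3-iodo-7-methyl-4,7-bis[(triethylsilyl)oxy]octa-2,5-dienoyl]-3,6-bis(methoxymethoxy)benzaldehyde | CC[Si](CC)(CC)O[C@H](/C=C/C(C)(C)O[Si](CC)(CC)CC)/C(I)=C/C(=O)c1c(OCOC)ccc(OCOC)c1C=O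
F5 | step 8 | 4-hydroxy-5,8-bis(methoxymethoxy)-3-[(1R,2E)-4-methyl-1,4-bis[(triethylsilyl)oxy]pent-2-en-1-yl]naphthalen-1(4H)-one | CC[Si](CC)(CC)O[C@H](/C=C/C(C)(C)O[Si](CC)(CC)CC)C1=CC(=O)c2c(OCOC)ccc(OCOC)c2C1O
F6 | step 6 | (4R,5E)-N-methoxy-N,7-dimethyl-4,7-bis[(triethylsilyl)oxy]oct-5-en-2-ynamide | CC[Si](CC)(CC)O[C@H](/C=C/C(C)(C)O[Si](CC)(CC)CC)C#CC(=O)N(C)OC
F7 | step 9 | 2-[(1R,2E)-1,4-dihydroxy-4-methylpent-2-en-1-yl]-5,8-bis(methoxymethoxy)naphthalene-1,4-dione | O[C@H](/C=C/C(C)(C)O)C1=CC(=O)c2c(OCOC)ccc(OCOC)c2C1=O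
F8 | step 9 | (1R,2E)-1-[5,8-bis(methoxymethoxy)-1,4-dioxo-1,4-dihydronaphthalen-2-yl]-4-hydroxy-4-methylpent-2-en-1-yl (2R)-2-methylbutanoate | CC[C@@H](C)C(=O)O[C@H](/C=C/C(C)(C)O)C1=CC(=O)c2c(OCOC)ccc(OCOC)c2C1=O
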